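Ring A is the 3-hydroxy-5-methoxyphenyl ring. Ring B is the central phenol: C1 carries the CH2CH2 bridge, C2 and C6 the 4-hydroxybenzyl groups, C3 and C4 are C–H, C5 carries OH. Rings C and D are the two 4-hydroxyphenyl rings.
Enabling feature: C2 and C6 of ring B, the two carbons flanking C1, bear the same 4-hydroxybenzyl group. A C2,C6-dibromide can therefore be coupled twice with one benzylzinc reagent without distinguishing the sites, and the same two bromines make C1–H the most acidic ring proton of a 2,4-dibromophenol ether.
Cuts: first the ring B aryl–CH2 bonds C2–CH2 and C6–CH2 (together), then the central bond of the bridge (as C=C, by olefination), then the C1–CHO bond of ring B.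
Forward: no ring is built. Ring B is formylated at C1 and joined to a ring A phosphonate to give a stilbene, which diimide saturates. Rings C and D are then attached in one twofold Negishi coupling, and hydrogenolysis removes four benzyl ethers.
Stereochemistry: the target has no stereocentre and no stereogenic double bond. The only stereo-element on the way, an E alkene, is erased by the diimide step.

Key step: step 10

Assumption: in the twofold coupling the less hindered C2–Br is taken to react first, so the transient monobromide is drawn with bromine left at C6. The opposite order would lead to the same product.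

Step 1
Reactants: 1 2,4-dibromophenol
Product: 2 1-(benzyloxy)-2,4-dibromobenzene
Conditions: BnBr, K2CO3, DMF, 25 °C
Reagents that add atoms: benzyl bromide, BrCc1ccccc1
Why: Williamson ether synthesis, in which K2CO3 ionises the acidic dibromophenol and the phenoxide displaces bromide from benzyl bromide by SN2, giving an ether that should tolerate amide bases, diimide and organozinc reagents and fall to hydrogenolysis at the end.

Step 2
Reactants: 2 1-(benzyloxy)-2,4-dibromobenzene
Product: 4 3-(benzyloxy)-2,6-dibromobenzaldehyde, via 2,6-dibromoaryllithium 3 (not isolated)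
Conditions: LiN(iPr)2 (commercial solution, 1.1 equiv), THF, −78 °C; DMF, −78 °C; then 1 M aq. HCl
Reagents that add atoms: N,N-dimethylformamide, CN(C)C=O
Why: Deprotonative lithiation followed by formylation with DMF, which should work because the C–H between the two bromines is by far the most acidic ring position, the hindered amide base deprotonates rather than exchanges bromine, the anion formed is already the most stabilised one (so bromine migration has no driving force), and at −78 °C it should outlast LiBr loss until DMF arrives.

Step 3
Reactants: 5 methyl 3-hydroxy-5-methoxybenzoate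
Product: 6 methyl 3-(benzyloxy)-5-methoxybenzoate
Conditions: BnBr, K2CO3, DMF, 25 °C
Reagents that add atoms: benzyl bromide, BrCc1ccccc1
Why: Williamson ether synthesis on the only acidic site, the carbonate base leaving the methyl ester untouched.

Step 4
Reactants: 6 methyl 3-(benzyloxy)-5-methoxybenzoate
Product: 7 [3-(benzyloxy)-5-methoxyphenyl]methanol
Conditions: LiAlH4, THF, 0 °C; then H2O, 15% aq. NaOH, H2O
Reagents that add atoms: none
Why: Hydride reduction of an aryl ester to the primary benzylic alcohol with LiAlH4, to which the aryl ethers are inert.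

Step 5
Reactants: 7 [3-(benzyloxy)-5-methoxyphenyl]methanol
Product: 8 1-(benzyloxy)-3-(bromomethyl)-5-methoxybenzene
Conditions: PBr3 (0.4 equiv), CH2Cl2, 0 °C
Reagents that add atoms: phosphorus tribromide, BrP(Br)Br
Why: Bromination of a primary benzylic alcohol with PBr3 through a phosphite ester that bromide displaces by SN2, under conditions too mild to cleave the aryl benzyl or methyl ether.

Step 6
Reactants: 8 1-(benzyloxy)-3-(bromomethyl)-5-methoxybenzene
Product: 9 diethyl [3-(benzyloxy)-5-methoxybenzyl]phosphonate
Conditions: P(OEt)3 (neat), 130 °C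
Reagents that add atoms: triethyl phosphite, CCOP(OCC)OCC
Why: Michaelis–Arbuzov reaction, in which the phosphite attacks the benzylic bromide by SN2 and bromide then dealkylates the phosphonium ion while the volatile by-product distils off.

Step 7
Reactants: 9 diethyl [3-(benzyloxy)-5-methoxybenzyl]phosphonate; 4 3-(benzyloxy)-2,6-dibromobenzaldehyde
Product: 11 (E)-1-(benzyloxy)-2,4-dibromo-3-[2-(3-benzyloxy-5-methoxyphenyl)ethenyl]benzene, via potassium phosphonate carbanion 10 (not isolated)
Conditions: 9 (1.2 equiv), KOtBu (1.15 equiv), THF, 0 °C; then 4, 0 → 25 °C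
Reagents that add atoms: none
Why: Horner–Wadsworth–Emmons olefination, in which the pre-formed benzylic carbanion adds reversibly to the non-enolisable, electrophilic aldehyde and phosphate leaves from the less crowded adduct to give the E alkene (a geometry of no later consequence), while forming the carbanion first keeps free alkoxide away from the base-sensitive 2,6-dibromobenzaldehyde.

Step 8
Reactants: 11 (E)-1-(benzyloxy)-2,4-dibromo-3-[2-(3-benzyloxy-5-methoxyphenyl)ethenyl]benzene
Product: 12 1-(benzyloxy)-2,4-dibromo-3-[2-(3-benzyloxy-5-methoxyphenyl)ethyl]benzene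
Conditions: TsNHNH2 (excess, in portions), NaOAc, DME/H2O, reflux
Reagents that add atoms: none
Why: Diimide reduction, in which HN=NH released from the sulfonyl hydrazide passes two hydrogens to the non-polar C=C bond through a concerted six-centre transition state and should leave intact the C–Br and O–benzyl bonds that hydrogenation over palladium would cleave.

Step 9
Reactants: 13 4-(benzyloxy)benzyl chloride
Product: 14 4-(benzyloxy)benzylzinc chloride (kept as a titrated THF solution, LiCl complex)
Conditions: Zn dust (1.5 equiv), LiCl (1.5 equiv), THF, 25 °C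
Reagents that add atoms: zinc, [Zn]
Why: LiCl-promoted direct insertion of zinc into a benzylic chloride, where LiCl takes the organozinc off the metal surface as a soluble complex, so the insertion should run at 25 °C with little Wurtz-type homocoupling.

Step 10
Reactants: 12 1-(benzyloxy)-2,4-dibromo-3-[2-(3-benzyloxy-5-methoxyphenyl)ethyl]benzene; 14 4-(benzyloxy)benzylzinc chloride (two equivalents are incorporated)
Product: 16 1-(benzyloxy)-2,4-bis[4-(benzyloxy)benzyl]-3-[2-(3-benzyloxy-5-methoxyphenyl)ethyl]benzene (tetra-O-benzyl target), via C6-monobromide 15 (not isolated)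
Conditions: 14 (3 equiv, slow addition), Pd(OAc)2 (5 mol%), SPhos (10 mol%), THF, 25 → 60 °C
Reagents that add atoms: none
Why: Pd(OAc)2 is reduced in the flask by 14 to a monoligated zerovalent palladium–SPhos species, which inserts into a C–Br bond, receives the benzyl group from zinc by transmetalation and forms the aryl–CH2 bond by reductive elimination from divalent palladium, after which the same cycle runs on monobromide 15. The closest known reaction type is the Negishi coupling of LiCl-solubilised benzylic zinc chlorides with ortho-substituted, electron-rich aryl bromides under bulky dialkylbiarylphosphine ligation, twofold couplings of dibromoarenes included. No ring is closed and no stereocentre is formed. Site selectivity is not needed because C2 and C6 of ring B receive the same group: C2–Br (one ortho neighbour) should react first and C6–Br (wedged between the bridge at C1 and the benzyloxy group at C5) second, and either order ends at 16. The selectivity that is needed is chemoselectivity for complete twofold coupling over protodebromination and benzyl–benzyl homocoupling, and it is secured by the electron-rich bulky ligand (fast oxidative addition into C–Br bonds ortho and para to oxygen, fast reductive elimination at the crowded centre), by slow addition of an excess of 14 and by the lack of β-hydrogens in the benzyl group. The aryl ethers and the saturated bridge of 12 are inert to the mild organozinc reagent, so nothing else in the substrate competes.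

Step 11
Reactants: 16 1-(benzyloxy)-2,4-bis[4-(benzyloxy)benzyl]-3-[2-(3-benzyloxy-5-methoxyphenyl)ethyl]benzene
Product: 17 3-[2-(3-hydroxy-5-methoxyphenyl)ethyl]-2,4-bis(4-hydroxybenzyl)phenol (CNP0518900.0)
Conditions: H2 (1 atm), 10% Pd/C, EtOAc/MeOH, 25 °C
Reagents that add atoms: none
Why: Catalytic hydrogenolysis of aryl benzyl ethers, in which all four O–CH2Ph bonds should be cleaved on palladium on carbon while the methyl ether, the diarylmethane and bibenzyl C–C bonds and the arene rings are stable at 1 atm and 25 °C.

Compound list
1 | 2,4-dibromophenol | Oc1ccc(Br)cc1Br | starting material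
2 | 1-(benzyloxy)-2,4-dibromobenzene | Brc1ccc(OCc2ccccc2)c(Br)c1 | intermediate
3 | [3-(benzyloxy)-2,6-dibromophenyl]lithium (not isolated) | [Li]c1c(Br)ccc(OCc2ccccc2)c1Br | intermediate
4 | 3-(benzyloxy)-2,6-dibromobenzaldehyde | O=Cc1c(Br)ccc(OCc2ccccc2)c1Br | intermediate
5 | methyl 3-hydroxy-5-methoxybenzoate | COC(=O)c1cc(O)cc(OC)c1 | starting material
6 | methyl 3-(benzyloxy)-5-methoxybenzoate | COC(=O)c1cc(OC)cc(OCc2ccccc2)c1 | intermediate
7 | [3-(benzyloxy)-5-methoxyphenyl]methanol | OCc1cc(OC)cc(OCc2ccccc2)c1 | intermediate
8 | 1-(benzyloxy)-3-(bromomethyl)-5-methoxybenzene | BrCc1cc(OC)cc(OCc2ccccc2)c1 | intermediate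
9 | diethyl [3-(benzyloxy)-5-methoxybenzyl]phosphonate | CCOP(=O)(Cc1cc(OC)cc(OCc2ccccc2)c1)OCC | intermediate
10 | potassium salt of the benzylic carbanion of 9 (not isolated) | [K+].CCOP(=O)([CH-]c1cc(OC)cc(OCc2ccccc2)c1)OCC | intermediate
11 | (E)-1-(benzyloxy)-2,4-dibromo-3-[2-(3-benzyloxy-5-methoxyphenyl)ethenyl]benzene | COc1cc(OCc2ccccc2)cc(/C=C/c2c(Br)ccc(OCc3ccccc3)c2Br)c1 | intermediate
12 | 1-(benzyloxy)-2,4-dibromo-3-[2-(3-benzyloxy-5-methoxyphenyl)ethyl]benzene | COc1cc(OCc2ccccc2)cc(CCc2c(Br)ccc(OCc3ccccc3)c2Br)c1 | intermediate
13 | 4-(benzyloxy)benzyl chloride | ClCc1ccc(OCc2ccccc2)cc1 | starting material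
14 | 4-(benzyloxy)benzylzinc chloride | Cl[Zn]Cc1ccc(OCc2ccccc2)cc1 | intermediate
15 | 1-(benzyloxy)-4-[4-(benzyloxy)benzyl]-2-bromo-3-[2-(3-benzyloxy-5-methoxyphenyl)ethyl]benzene (not isolated) | COc1cc(OCc2ccccc2)cc(CCc2c(Cc3ccc(OCc4ccccc4)cc3)ccc(OCc3ccccc3)c2Br)c1 | intermediate
16 | 1-(benzyloxy)-2,4-bis[4-(benzyloxy)benzyl]-3-[2-(3-benzyloxy-5-methoxyphenyl)ethyl]benzene | COc1cc(OCc2ccccc2)cc(CCc2c(Cc3ccc(OCc4ccccc4)cc3)ccc(OCc3ccccc3)c2Cc2ccc(OCc3ccccc3)cc2)c1 | intermediate
17 | 3-[2-(3-hydroxy-5-methoxyphenyl)ethyl]-2,4-bis(4-hydroxybenzyl)phenol | COc1cc(O)cc(CCc2c(Cc3ccc(O)cc3)ccc(O)c2Cc2ccc(O)cc2)c1 | target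

Total step count: 11
Longest linear sequence: 8 steps (from 5 through steps 3, 4, 5, 6, 7, 8, 10 and 11)

Steps most likely to fail

Step 10. Oxidative addition at the C6–Br bond, wedged between the bridge and the benzyloxy group, may lag. Protodebromination and homocoupling of the zinc reagent could then use up the material before both bonds are made.
The fallback reverses the polarity. It sets out from 12 and comes back at 17.
- Both bromines of 12 are exchanged with t-BuLi (four equivalents, THF/Et2O, −78 °C) to give the C2,C6-dilithioarene F1.
- F1 is added to commercial 4-(benzyloxy)benzaldehyde (O=Cc1ccc(OCc2ccccc2)cc1) and, after an aqueous quench, should give the bis(diarylcarbinol) F2 as a mixture of diastereomers whose stereocentres are lost again.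
- Hydrogenation of F2 over Pd/C in EtOH/AcOH should cleave the two doubly benzylic C–OH bonds together with the four benzyl ethers and deliver 17 directly.
- The same C2–C and C6–C bonds are formed, but no catalyst has to enter the crowded C–Br bond.
- Strong acid is avoided throughout, because a free diarylmethyl cation could be captured by ring A with closure of a seven-membered ring.

Step 2. Two processes may erode the regiochemical integrity of the anion before DMF is added. One is loss of LiBr from the aryllithium to an aryne. The other is bromine migration through bromine–lithium exchange between the aryllithium and unreacted 2.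
The fallback replaces bromine by chlorine, which neither exchanges with lithium nor leaves readily. It sets out from 9 (ring A half unchanged) and comes back at 16.
- Commercial 2,4-dichlorophenol is benzylated (BnBr, K2CO3) to 1-(benzyloxy)-2,4-dichlorobenzene F3.
- Lithium 2,2,6,6-tetramethylpiperidide (THF, −78 °C) removes the proton between the chlorines to give the 2,6-dichloroaryllithium F4.
- DMF followed by aqueous HCl converts F4 into 3-(benzyloxy)-2,6-dichlorobenzaldehyde F5.
- Carbanion 10, made from 9 as before, turns F5 into the (E)-dichlorostilbene F6, and diimide saturates this to the dichlorobibenzyl F7.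
- Twofold Negishi coupling of F7 with 14 under Pd(OAc)2/SPhos, a system competent for aryl chlorides, in refluxing THF should lead through the C6-monochloride F8 to 16.

Step 8. Hydrogen transfer from diimide to an alkene shielded by two ortho bromines may be slower than the self-disproportionation of diimide. Conversion would then stall and leave alkene and alkane together.
The fallback postpones the saturation. It sets out from 11 and comes back at 17.
- Stilbene 11 itself is submitted to the twofold coupling with 14 under the conditions of step 10.
- This should give, through the C6-monobromostilbene F9, the tetra-O-benzyl stilbene F10.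
- The final hydrogenation over Pd/C then saturates the C=C bond in the same operation that removes the four benzyl groups, giving 17 with one step fewer.

Further compounds
F1 | step 10 | 1-(benzyloxy)-3-[2-(3-benzyloxy-5-methoxyphenyl)ethyl]-2,4-dilithiobenzene | COc1cc(OCc2ccccc2)cc(CCc2c([Li])ccc(OCc3ccccc3)c2[Li])c1
F2 | step 10 | 1-(benzyloxy)-2,4-bis{[4-(benzyloxy)phenyl](hydroxy)methyl}-3-[2-(3-benzyloxy-5-methoxyphenyl)ethyl]benzene (mixture of diastereomers) | COc1cc(OCc2ccccc2)cc(CCc2c(C(O)c3ccc(OCc4ccccc4)cc3)ccc(OCc3ccccc3)c2C(O)c2ccc(OCc3ccccc3)cc2)c1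
F3 | step 2 | 1-(benzyloxy)-2,4-dichlorobenzene | Clc1ccc(OCc2ccccc2)c(Cl)c1
F4 | step 2 | [3-(benzyloxy)-2,6-dichlorophenyl]lithium | [Li]c1c(Cl)ccc(OCc2ccccc2)c1Cl
F5 | step 2 | 3-(benzyloxy)-2,6-dichlorobenzaldehyde | O=Cc1c(Cl)ccc(OCc2ccccc2)c1Cl
F6 | step 2 | (E)-1-(benzyloxy)-2,4-dichloro-3-[2-(3-benzyloxy-5-methoxyphenyl)ethenyl]benzene | COc1cc(OCc2ccccc2)cc(/C=C/c2c(Cl)ccc(OCc3ccccc3)c2Cl)c1
F7 | step 2 | 1-(benzyloxy)-2,4-dichloro-3-[2-(3-benzyloxy-5-methoxyphenyl)ethyl]benzene | COc1cc(OCc2ccccc2)cc(CCc2c(Cl)ccc(OCc3ccccc3)c2Cl)c1
F8 | step 2 | 1-(benzyloxy)-4-[4-(benzyloxy)benzyl]-2-chloro-3-[2-(3-benzyloxy-5-methoxyphenyl)ethyl]benzene | COc1cc(OCc2ccccc2)cc(CCc2c(Cc3ccc(OCc4ccccc4)cc3)ccc(OCc3ccccc3)c2Cl)c1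
F9 | step 8 | (E)-1-(benzyloxy)-4-[4-(benzyloxy)benzyl]-2-bromo-3-[2-(3-benzyloxy-5-methoxyphenyl)ethenyl]benzene | COc1cc(OCc2ccccc2)cc(/C=C/c2c(Cc3ccc(OCc4ccccc4)cc3)ccc(OCc3ccccc3)c2Br)c1
F10 | step 8 | (E)-1-(benzyloxy)-2,4-bis[4-(benzyloxy)benzyl]-3-[2-(3-benzyloxy-5-methoxyphenyl)ethenyl]benzene | COc1cc(OCc2ccccc2)cc(/C=C/c2c(Cc3ccc(OCc4ccccc4)cc3)ccc(OCc3ccccc3)c2Cc2ccc(OCc3ccccc3)cc2)c1
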